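**Retrosynthetic overview**

1. The strategy rests on the cyclohexane C5–C10. Its substituents (C5 isopropenyl, C6 lactone O, C7 lactone C, C8 O-angelate, C9 O-acetate, the two-carbon enol acetate arm on C10) are all equatorial and only the C10 methyl is axial. The contiguous triad C9–O / quaternary C10 / C5–isopropenyl is therefore read as an E-configured alkynyl epoxide opened at C10 with inversion by a 2-methylpropenyl group through one chair.
2. Endgame: the Z enol acetate comes last, from the C10 ethynyl group by Ru-catalysed addition of AcOH; before it the O8 angelate, the O9 acetate and the C13 methylene (formylation, then formaldehyde).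
3. Ring order: the carbocycle is closed first by the C5–C10 bond (epoxide-initiated cation–olefin closure of an open C5–C10 chain); the γ-lactone is closed second, from O6 onto C12.
4. Chain assembly: C5–C6 by Felkin addition of 2-methyl-1-propenylmagnesium bromide to a C6 aldehyde; the C9/C10 epoxide by hydroxyl-directed epoxidation; C7–C8 by an Evans syn-aldol of a succinate imide with (E)-3-methylpent-2-en-4-ynal.

Key step: step 10

Remark: atom labels C1–C15 follow the elemane skeleton (ring C5–C10; C1/C2 the two-carbon arm on C10; C14 the C10 methyl; C4 with C3 and C15 the isopropenyl group; C11, C12, C13 the lactone unit on C7). The C9 hydroxyl is capped as a TES ether during the basic α-methylenation (steps 13–16) so that the O8 silyl group cannot migrate and the lactone cannot shift to O8.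

**Route**

Step 1
Reactants: 1 (2E)-3-methylpent-2-en-4-yn-1-ol
Product: 2 (2E)-3-methylpent-2-en-4-ynal
Conditions: MnO2 (activated, excess), CH2Cl2, rt; filtered solution used directly
Reagents that add atoms: none
Why: Heterogeneous MnO2 oxidation is selective for the allylic alcohol and should leave the E alkene and the terminal alkyne untouched.

Step 2
Reactants: 3 mono-tert-butyl succinate; 4 (4R)-4-benzyl-1,3-oxazolidin-2-one
Product: 6 tert-butyl 4-[(4R)-4-benzyl-2-oxo-1,3-oxazolidin-3-yl]-4-oxobutanoate, via mixed pivalic anhydride 5 (not isolated)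
Conditions: PivCl, Et3N, THF, −20 °C; then 4, LiCl, −20 °C to rt
Reagents that add atoms: pivaloyl chloride CC(C)(C)C(Cl)=O (its atoms stay only in 5)
Why: Mixed-anhydride N-acylation of the oxazolidinone under LiCl/Et3N activation should occur at the unhindered succinyl carbonyl, with the tert-butyl ester inert.

Step 3
Reactants: 6 tert-butyl 4-[(4R)-4-benzyl-2-oxo-1,3-oxazolidin-3-yl]-4-oxobutanoate; 2 (2E)-3-methylpent-2-en-4-ynal
Product: 9 syn-aldol adduct tert-butyl (3R,4S,5E)-3-{[(4R)-4-benzyl-2-oxo-1,3-oxazolidin-3-yl]carbonyl}-4-hydroxy-6-methyloct-5-en-7-ynoate, via Z dibutylboron enolate 7 (not isolated), via dibutylboron aldolate 8 (not isolated)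
Conditions: Bu2BOTf, iPr2NEt, CH2Cl2, 0 °C; then 2, −78 to 0 °C; then pH 7 buffer, MeOH, 30% H2O2, 0 °C
Reagents that add atoms: dibutylboron triflate CCCCB(CCCC)OS(=O)(=O)C(F)(F)F (boron stays only in 7 and 8)
Why: Evans boron syn-aldol: soft enolisation should give only the Z enolate of the imide (the ester is not enolised), and the Zimmerman–Traxler chair with the aldehyde approaching anti to the benzyl group sets C7 (R) and C8 (S) syn.

Step 4
Reactants: 9 syn-aldol adduct
Product: 10 tert-butyl (3R,4R)-3-{[(4R)-4-benzyl-2-oxo-1,3-oxazolidin-3-yl]carbonyl}-4-[(2S,3S)-3-ethynyl-3-methyloxiran-2-yl]-4-hydroxybutanoate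
Conditions: mCPBA, NaHCO3, CH2Cl2, 0 °C
Reagents that add atoms: mCPBA OOC(=O)c1cccc(Cl)c1
Why: Hydroxyl-directed (Henbest) peracid epoxidation: A1,3 strain from the C14 methyl cis to C8 holds the C8–H bond in the alkene plane, so the peracid is delivered from the hydroxyl face and should give the threo epoxy alcohol (C9 S, C10 S), the alkyne being far less reactive.

Step 5
Reactants: 10 epoxy alcohol
Product: 11 tert-butyl (3R,4R)-3-{[(4R)-4-benzyl-2-oxo-1,3-oxazolidin-3-yl]carbonyl}-4-[(tert-butyldimethylsilyl)oxy]-4-[(2S,3S)-3-ethynyl-3-methyloxiran-2-yl]butanoate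
Conditions: TBSCl, imidazole, DMAP (cat.), DMF, rt to 35 °C
Reagents that add atoms: TBSCl CC(C)(C)[Si](C)(C)Cl
Why: Silylation under basic, non-Lewis-acidic conditions should protect O8 without opening the acid-labile tertiary propargylic epoxide or triggering retro-aldol.

Step 6
Reactants: 11 TBS ether
Product: 12 tert-butyl (3S,4R)-4-[(tert-butyldimethylsilyl)oxy]-4-[(2S,3S)-3-ethynyl-3-methyloxiran-2-yl]-3-(hydroxymethyl)butanoate
Conditions: LiBH4, MeOH (1 equiv), THF, 0 °C; cold aq. NH4Cl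
Reagents that add atoms: none
Why: Reductive removal of the auxiliary: LiBH4 reduces the activated imide carbonyl much faster than the tert-butyl ester or the trisubstituted epoxide, and a cold quench should prevent lactonisation of the γ-hydroxy ester.

Step 7
Reactants: 12 primary alcohol
Product: 13 tert-butyl (3R,4R)-4-[(tert-butyldimethylsilyl)oxy]-4-[(2S,3S)-3-ethynyl-3-methyloxiran-2-yl]-3-formylbutanoate
Conditions: Dess–Martin periodinane, NaHCO3, CH2Cl2, 0 °C to rt; used at once
Reagents that add atoms: none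
Why: Buffered Dess–Martin oxidation is neutral and should give the C6 aldehyde without epimerising C7 or eliminating the β-silyloxy group.

Step 8
Reactants: 13 C6 aldehyde; 14 2-methyl-1-propenylmagnesium bromide
Product: 15 tert-butyl (3S,4R)-4-[(tert-butyldimethylsilyl)oxy]-4-[(2S,3S)-3-ethynyl-3-methyloxiran-2-yl]-3-[(1R)-1-hydroxy-3-methylbut-2-en-1-yl]butanoate
Conditions: 14 (3 equiv), THF, −78 °C; sat. aq. NH4Cl at −78 °C
Reagents that add atoms: none
Why: Felkin–Anh addition of the alkenyl Grignard reagent, with the branched C8 carbon as the large group anti to the nucleophile, should set C6 (R, hydroxyl syn to the C11 arm in the zigzag); excess reagent covers any loss to the alkyne C–H, and at −78 °C the ester and the epoxide are not attacked.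

Step 9
Reactants: 15 allylic alcohol
Product: 16 tert-butyl (3S,4R)-4-[(tert-butyldimethylsilyl)oxy]-4-[(2S,3S)-3-ethynyl-3-methyloxiran-2-yl]-3-{(1R)-3-methyl-1-[(triethylsilyl)oxy]but-2-en-1-yl}butanoate
Conditions: TESCl, imidazole, DMAP (cat.), CH2Cl2, 0 °C to rt
Reagents that add atoms: TESCl CC[Si](Cl)(CC)CC
Why: Standard silylation caps O6 so that it cannot compete as a nucleophile or lactonise, with a group that can later be removed in the presence of the O8 TBS ether.

Step 10
Reactants: 16 acyclic epoxy alkene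
Product: 17 tert-butyl 2-[(1S,2R,3R,4R,5S,6R)-2-[(tert-butyldimethylsilyl)oxy]-4-ethynyl-3-hydroxy-4-methyl-5-(prop-1-en-2-yl)-6-[(triethylsilyl)oxy]cyclohexyl]acetate
Conditions: Et2AlCl (2.5 equiv), CH2Cl2, −78 to −40 °C; aq. KNaC4H4O6 (potassium sodium tartrate)
Reagents that add atoms: none
Why: Proposed new method: Et2AlCl binds the epoxide oxygen, the tertiary propargylic C10–O bond stretches while the secondary C9–O bond next to the oxygenated C8 stays intact, C5 of the 2-methylpropenyl group attacks C10 from the side opposite the oxygen, and the tertiary C4 cation sheds a methyl proton (taken up by an ethyl group on aluminium) to leave the isopropenyl group and the C9 aluminium alkoxide. The closest known reaction types are Lewis-acid epoxide-initiated cation–olefin cyclisations of epoxy polyenes and the Prins–ene closure of citronellal to isopulegol; an alkynyl epoxide initiator combined with this isopropenyl-forming termination has not been shown. The cyclohexane C5–C10 closes by the C5–C10 bond in a six-membered mode that is endo for the epoxide (C9 and C10 both in the ring) and exo for the alkene (C4 outside the ring). C10 is set by inversion of the E-derived epoxide carbon (methyl axial, ethynyl equatorial); C5 is set by the chair in which the C5=C4 unit, OTES, CH2CO2tBu, OTBS and the C9–O bond are all equatorial, the axial alkenyl alternative being disfavoured by A1,3 strain; C6 to C9 are carried over unchanged. The step needs C10–O rather than C9–O cleavage, carbon rather than oxygen capture, and a tight ion pair; propargylic stabilisation at C10, the silyl caps on O6 and O8, the single low-energy all-trans chair and the low temperature in CH2Cl2 should secure these.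

Step 11
Reactants: 17 cyclohexanol
Product: 18 tert-butyl 2-[(1S,2R,3R,4R,5S,6R)-2-[(tert-butyldimethylsilyl)oxy]-4-ethynyl-3,6-dihydroxy-4-methyl-5-(prop-1-en-2-yl)cyclohexyl]acetate
Conditions: PPTS (cat.), MeOH–CH2Cl2, 0 °C
Reagents that add atoms: none
Why: Mild acid methanolysis should cleave the secondary TES ether at O6 far faster than the TBS ether at O8.

Step 12
Reactants: 18 diol tert-butyl ester
Product: 21 trans-fused γ-lactone (3aS,4R,5R,6R,7S,7aR)-4-[(tert-butyldimethylsilyl)oxy]-6-ethynyl-5-hydroxy-6-methyl-7-(prop-1-en-2-yl)hexahydro-1-benzofuran-2(3H)-one, via tris(trimethylsilyl) derivative 19 (not isolated), via hydroxy acid 20 (not isolated)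
Conditions: TMSOTf (4 equiv), 2,6-lutidine, CH2Cl2, 0 °C; then aq. citric acid, THF, rt; then PPTS (cat.), toluene, 50 °C
Reagents that add atoms: TMSOTf C[Si](C)(C)OS(=O)(=O)C(F)(F)F (silicon stays only in 19)
Why: Silyl triflate cleavage of the tert-butyl ester under lutidine buffering spares the isopropenyl group and the TBS ether; mild acid then frees the acid and the TMS ethers, and acid-catalysed lactonisation can only engage O6 (O8 is silylated, O9 cannot reach C12), the trans-diequatorial C6/C7 pair giving the trans-fused ring with no stereocentre touched.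

Step 13
Reactants: 21 hydroxy lactone
Product: 22 (3aS,4R,5R,6R,7S,7aR)-4-[(tert-butyldimethylsilyl)oxy]-6-ethynyl-6-methyl-7-(prop-1-en-2-yl)-5-[(triethylsilyl)oxy]hexahydro-1-benzofuran-2(3H)-one
Conditions: TESOTf, 2,6-lutidine, CH2Cl2, −78 to 0 °C
Reagents that add atoms: TESOTf CC[Si](CC)(CC)OS(=O)(=O)C(F)(F)F
Why: Triflate silylation should cap the hindered C9 hydroxyl, so that no alkoxide next to the O8 TBS ether exists under the basic conditions of steps 14 and 15.

Step 14
Reactants: 22 bis-silyl lactone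
Product: 23 (3aS,4R,5R,6R,7S,7aR)-4-[(tert-butyldimethylsilyl)oxy]-6-ethynyl-3-(hydroxymethylidene)-6-methyl-7-(prop-1-en-2-yl)-5-[(triethylsilyl)oxy]hexahydro-1-benzofuran-2(3H)-one
Conditions: NaH, HCO2Et, EtOH (cat.), THF, 0 °C to rt; cold aq. NH4Cl; used crude
Reagents that add atoms: ethyl formate CCOC=O
Why: Claisen formylation of the lactone at C11 is driven by formation of the stabilised formyl-lactone enolate, and the alkoxide base present should not deprotonate the terminal alkyne.

Step 15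
Reactants: 23 hydroxymethylene lactone
Product: 24 (3aS,4R,5R,6R,7S,7aR)-4-[(tert-butyldimethylsilyl)oxy]-6-ethynyl-6-methyl-3-methylidene-7-(prop-1-en-2-yl)-5-[(triethylsilyl)oxy]hexahydro-1-benzofuran-2(3H)-one
Conditions: (CH2O)n, K2CO3, THF, 50 °C
Reagents that add atoms: formaldehyde (from paraformaldehyde) C=O
Why: Deformylative methylenation: aldol addition to formaldehyde, formyl transfer to the new alkoxide and E1cB loss of formate should give the α-methylene lactone carrying C13.

Step 16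
Reactants: 24 bis-silyl α-methylene lactone
Product: 25 (3aS,4R,5R,6R,7S,7aR)-4-[(tert-butyldimethylsilyl)oxy]-6-ethynyl-5-hydroxy-6-methyl-3-methylidene-7-(prop-1-en-2-yl)hexahydro-1-benzofuran-2(3H)-one
Conditions: PPTS, MeOH–CH2Cl2, 0 °C to rt
Reagents that add atoms: none
Why: Acid methanolysis should remove the TES ether at O9 selectively over the TBS ether at O8, and the acidic medium does not add methanol to the methylene lactone.

Step 17
Reactants: 25 C9 alcohol
Product: 26 (3aS,4R,5R,6R,7S,7aR)-4-[(tert-butyldimethylsilyl)oxy]-6-ethynyl-6-methyl-3-methylidene-2-oxo-7-(prop-1-en-2-yl)octahydro-1-benzofuran-5-yl acetate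
Conditions: Ac2O, DMAP, pyridine, CH2Cl2, rt
Reagents that add atoms: acetic anhydride CC(=O)OC(C)=O
Why: DMAP-catalysed acetylation should acylate the hindered equatorial C9 hydroxyl, the only free hydroxyl in the molecule.

Step 18
Reactants: 26 C9 acetate
Product: 27 (3aR,4R,5R,6R,7S,7aR)-6-ethynyl-4-hydroxy-6-methyl-3-methylidene-2-oxo-7-(prop-1-en-2-yl)octahydro-1-benzofuran-5-yl acetate
Conditions: HF·pyridine, pyridine, THF, 0 °C to rt
Reagents that add atoms: none
Why: Buffered HF·pyridine cleaves the TBS ether under weakly acidic conditions that should neither move the acetate to O8 nor touch the methylene lactone.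

Step 19
Reactants: 27 C8 alcohol; 28 angelic acid
Product: 30 (3aS,4R,5R,6R,7S,7aR)-5-(acetyloxy)-6-ethynyl-6-methyl-3-methylidene-2-oxo-7-(prop-1-en-2-yl)octahydro-1-benzofuran-4-yl (2Z)-2-methylbut-2-enoate, via angelic 2,4,6-trichlorobenzoic anhydride 29 (not isolated)
Conditions: 28, 2,4,6-trichlorobenzoyl chloride, Et3N, toluene, rt; then 27, 75 °C
Reagents that add atoms: 2,4,6-trichlorobenzoyl chloride O=C(Cl)c1c(Cl)cc(Cl)cc1Cl (its atoms stay only in 29)
Why: Yamaguchi-type esterification: the alcohol attacks the angeloyl carbonyl of the mixed anhydride (the aryl carbonyl is shielded by two ortho chlorines), and without a nucleophilic catalyst the Z geometry of the angelate should be kept.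

Step 20
Reactants: 30 terminal alkyne
Product: 31 target CNP0582479.1
Conditions: Ru(methallyl)2(dppb) (5 mol %), AcOH (2 equiv), toluene, 60 °C
Reagents that add atoms: acetic acid CC(=O)O
Why: Ruthenium-catalysed anti-Markovnikov hydro-acyloxylation through a ruthenium vinylidene, which only a terminal alkyne can form, should add acetate to the terminal carbon and give the Z enol acetate, leaving the three alkenes untouched; it is placed last because the enol acetate is labile.

**Compound list**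

1 | (2E)-3-methylpent-2-en-4-yn-1-ol | OC/C=C(\C)C#C | starting material
2 | (2E)-3-methylpent-2-en-4-ynal | O=C/C=C(\C)C#C | intermediate
3 | mono-tert-butyl succinate (4-tert-butoxy-4-oxobutanoic acid) | OC(=O)CCC(=O)OC(C)(C)C | starting material
4 | (4R)-4-benzyl-1,3-oxazolidin-2-one | O=C1N[C@H](Cc2ccccc2)CO1 | starting material
5 | 4-tert-butoxy-4-oxobutanoic pivalic anhydride | CC(C)(C)OC(=O)CCC(=O)OC(=O)C(C)(C)C | intermediate
6 | tert-butyl 4-[(4R)-4-benzyl-2-oxo-1,3-oxazolidin-3-yl]-4-oxobutanoate | CC(C)(C)OC(=O)CCC(=O)N1[C@H](Cc2ccccc2)COC1=O | intermediate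
7 | Z dibutylboron enolate of 6 (OB cis to the CH2CO2tBu arm) | CC(C)(C)OC(=O)C/C=C(\OB(CCCC)CCCC)N1[C@H](Cc2ccccc2)COC1=O | intermediate
8 | dibutylboron aldolate (O8-boryl derivative of 9) | O=C1OC[C@@H](Cc2ccccc2)N1C(=O)[C@H](CC(=O)OC(C)(C)C)[C@@H](OB(CCCC)CCCC)/C=C(\C)C#C | intermediate
9 | tert-butyl (3R,4S,5E)-3-{[(4R)-4-benzyl-2-oxo-1,3-oxazolidin-3-yl]carbonyl}-4-hydroxy-6-methyloct-5-en-7-ynoate | O=C1OC[C@@H](Cc2ccccc2)N1C(=O)[C@H](CC(=O)OC(C)(C)C)[C@@H](O)/C=C(\C)C#C | intermediate
10 | tert-butyl (3R,4R)-3-{[(4R)-4-benzyl-2-oxo-1,3-oxazolidin-3-yl]carbonyl}-4-[(2S,3S)-3-ethynyl-3-methyloxiran-2-yl]-4-hydroxybutanoate | O=C1OC[C@@H](Cc2ccccc2)N1C(=O)[C@H](CC(=O)OC(C)(C)C)[C@@H](O)[C@@H]1O[C@@]1(C)C#C | intermediate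
11 | tert-butyl (3R,4R)-3-{[(4R)-4-benzyl-2-oxo-1,3-oxazolidin-3-yl]carbonyl}-4-[(tert-butyldimethylsilyl)oxy]-4-[(2S,3S)-3-ethynyl-3-methyloxiran-2-yl]butanoate | O=C1OC[C@@H](Cc2ccccc2)N1C(=O)[C@H](CC(=O)OC(C)(C)C)[C@@H](O[Si](C)(C)C(C)(C)C)[C@@H]1O[C@@]1(C)C#C | intermediate
12 | tert-butyl (3S,4R)-4-[(tert-butyldimethylsilyl)oxy]-4-[(2S,3S)-3-ethynyl-3-methyloxiran-2-yl]-3-(hydroxymethyl)butanoate | OC[C@H](CC(=O)OC(C)(C)C)[C@@H](O[Si](C)(C)C(C)(C)C)[C@@H]1O[C@@]1(C)C#C | intermediate
13 | tert-butyl (3R,4R)-4-[(tert-butyldimethylsilyl)oxy]-4-[(2S,3S)-3-ethynyl-3-methyloxiran-2-yl]-3-formylbutanoate | O=C[C@H](CC(=O)OC(C)(C)C)[C@@H](O[Si](C)(C)C(C)(C)C)[C@@H]1O[C@@]1(C)C#C | intermediate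
14 | 2-methyl-1-propenylmagnesium bromide | CC(C)=C[Mg]Br | starting material
15 | tert-butyl (3S,4R)-4-[(tert-butyldimethylsilyl)oxy]-4-[(2S,3S)-3-ethynyl-3-methyloxiran-2-yl]-3-[(1R)-1-hydroxy-3-methylbut-2-en-1-yl]butanoate | CC(C)=C[C@@H](O)[C@H](CC(=O)OC(C)(C)C)[C@@H](O[Si](C)(C)C(C)(C)C)[C@@H]1O[C@@]1(C)C#C | intermediate
16 | tert-butyl (3S,4R)-4-[(tert-butyldimethylsilyl)oxy]-4-[(2S,3S)-3-ethynyl-3-methyloxiran-2-yl]-3-{(1R)-3-methyl-1-[(triethylsilyl)oxy]but-2-en-1-yl}butanoate | CC(C)=C[C@@H](O[Si](CC)(CC)CC)[C@H](CC(=O)OC(C)(C)C)[C@@H](O[Si](C)(C)C(C)(C)C)[C@@H]1O[C@@]1(C)C#C | intermediate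
17 | tert-butyl 2-[(1S,2R,3R,4R,5S,6R)-2-[(tert-butyldimethylsilyl)oxy]-4-ethynyl-3-hydroxy-4-methyl-5-(prop-1-en-2-yl)-6-[(triethylsilyl)oxy]cyclohexyl]acetate | CC(=C)[C@@H]1[C@@H](O[Si](CC)(CC)CC)[C@H](CC(=O)OC(C)(C)C)[C@@H](O[Si](C)(C)C(C)(C)C)[C@H](O)[C@@]1(C)C#C | intermediate
18 | tert-butyl 2-[(1S,2R,3R,4R,5S,6R)-2-[(tert-butyldimethylsilyl)oxy]-4-ethynyl-3,6-dihydroxy-4-methyl-5-(prop-1-en-2-yl)cyclohexyl]acetate | CC(=C)[C@@H]1[C@@H](O)[C@H](CC(=O)OC(C)(C)C)[C@@H](O[Si](C)(C)C(C)(C)C)[C@H](O)[C@@]1(C)C#C | intermediate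
19 | trimethylsilyl 2-[(1S,2R,3R,4R,5S,6R)-2-[(tert-butyldimethylsilyl)oxy]-4-ethynyl-4-methyl-5-(prop-1-en-2-yl)-3,6-bis[(trimethylsilyl)oxy]cyclohexyl]acetate | CC(=C)[C@@H]1[C@@H](O[Si](C)(C)C)[C@H](CC(=O)O[Si](C)(C)C)[C@@H](O[Si](C)(C)C(C)(C)C)[C@H](O[Si](C)(C)C)[C@@]1(C)C#C | intermediate
20 | 2-[(1S,2R,3R,4R,5S,6R)-2-[(tert-butyldimethylsilyl)oxy]-4-ethynyl-3,6-dihydroxy-4-methyl-5-(prop-1-en-2-yl)cyclohexyl]acetic acid | CC(=C)[C@@H]1[C@@H](O)[C@H](CC(=O)O)[C@@H](O[Si](C)(C)C(C)(C)C)[C@H](O)[C@@]1(C)C#C | intermediate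
21 | (3aS,4R,5R,6R,7S,7aR)-4-[(tert-butyldimethylsilyl)oxy]-6-ethynyl-5-hydroxy-6-methyl-7-(prop-1-en-2-yl)hexahydro-1-benzofuran-2(3H)-one | O=C1O[C@H]2[C@H](C1)[C@@H](O[Si](C)(C)C(C)(C)C)[C@H](O)[C@@](C)(C#C)[C@@H]2C(=C)C | intermediate
22 | (3aS,4R,5R,6R,7S,7aR)-4-[(tert-butyldimethylsilyl)oxy]-6-ethynyl-6-methyl-7-(prop-1-en-2-yl)-5-[(triethylsilyl)oxy]hexahydro-1-benzofuran-2(3H)-one | O=C1O[C@H]2[C@H](C1)[C@@H](O[Si](C)(C)C(C)(C)C)[C@H](O[Si](CC)(CC)CC)[C@@](C)(C#C)[C@@H]2C(=C)C | intermediate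
23 | (3aS,4R,5R,6R,7S,7aR)-4-[(tert-butyldimethylsilyl)oxy]-6-ethynyl-3-(hydroxymethylidene)-6-methyl-7-(prop-1-en-2-yl)-5-[(triethylsilyl)oxy]hexahydro-1-benzofuran-2(3H)-one (enol form of the 3-formyl lactone) | OC=C1C(=O)O[C@H]2[C@H]1[C@@H](O[Si](C)(C)C(C)(C)C)[C@H](O[Si](CC)(CC)CC)[C@@](C)(C#C)[C@@H]2C(=C)C | intermediate
24 | (3aS,4R,5R,6R,7S,7aR)-4-[(tert-butyldimethylsilyl)oxy]-6-ethynyl-6-methyl-3-methylidene-7-(prop-1-en-2-yl)-5-[(triethylsilyl)oxy]hexahydro-1-benzofuran-2(3H)-one | C=C1C(=O)O[C@H]2[C@H]1[C@@H](O[Si](C)(C)C(C)(C)C)[C@H](O[Si](CC)(CC)CC)[C@@](C)(C#C)[C@@H]2C(=C)C | intermediate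
25 | (3aS,4R,5R,6R,7S,7aR)-4-[(tert-butyldimethylsilyl)oxy]-6-ethynyl-5-hydroxy-6-methyl-3-methylidene-7-(prop-1-en-2-yl)hexahydro-1-benzofuran-2(3H)-one | C=C1C(=O)O[C@H]2[C@H]1[C@@H](O[Si](C)(C)C(C)(C)C)[C@H](O)[C@@](C)(C#C)[C@@H]2C(=C)C | intermediate
26 | (3aS,4R,5R,6R,7S,7aR)-4-[(tert-butyldimethylsilyl)oxy]-6-ethynyl-6-methyl-3-methylidene-2-oxo-7-(prop-1-en-2-yl)octahydro-1-benzofuran-5-yl acetate | C=C1C(=O)O[C@H]2[C@H]1[C@@H](O[Si](C)(C)C(C)(C)C)[C@H](OC(C)=O)[C@@](C)(C#C)[C@@H]2C(=C)C | intermediate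
27 | (3aR,4R,5R,6R,7S,7aR)-6-ethynyl-4-hydroxy-6-methyl-3-methylidene-2-oxo-7-(prop-1-en-2-yl)octahydro-1-benzofuran-5-yl acetate | C=C1C(=O)O[C@H]2[C@H]1[C@@H](O)[C@H](OC(C)=O)[C@@](C)(C#C)[C@@H]2C(=C)C | intermediate
28 | angelic acid, (2Z)-2-methylbut-2-enoic acid | C/C=C(/C)C(=O)O | starting material
29 | (2Z)-2-methylbut-2-enoic 2,4,6-trichlorobenzoic anhydride | C/C=C(/C)C(=O)OC(=O)c1c(Cl)cc(Cl)cc1Cl | intermediate
30 | (3aS,4R,5R,6R,7S,7aR)-5-(acetyloxy)-6-ethynyl-6-methyl-3-methylidene-2-oxo-7-(prop-1-en-2-yl)octahydro-1-benzofuran-4-yl (2Z)-2-methylbut-2-enoate | C=C1C(=O)O[C@H]2[C@H]1[C@@H](OC(=O)/C(C)=C\C)[C@H](OC(C)=O)[C@@](C)(C#C)[C@@H]2C(=C)C | intermediate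
31 | (3aS,4R,5R,6S,7S,7aR)-5-(acetyloxy)-6-[(Z)-2-(acetyloxy)ethenyl]-6-methyl-3-methylidene-2-oxo-7-(prop-1-en-2-yl)octahydro-1-benzofuran-4-yl (2Z)-2-methylbut-2-enoate, CNP0582479.1 | C=C1C(=O)O[C@H]2[C@H]1[C@@H](OC(=O)/C(C)=C\C)[C@H](OC(C)=O)[C@@](C)(/C=C\OC(C)=O)[C@@H]2C(=C)C | target

**Step count**

Total: 20 steps. Longest linear sequence: 19 steps (steps 2 to 20 from 3 and 4; the arm through step 1 is equally long).

**Steps most likely to fail**

Step 10. The ion pair may loosen into a free propargylic/allenyl cation, so that the C10 configuration is no longer tied to the epoxide geometry. A 1,2-hydride shift from C9 (Meinwald rearrangement), capture of C10 by the O6 silyl ether, the ester carbonyl or chloride, and ionisation of the allylic C6–O bond may also compete with carbon–carbon bond formation. The fallback is a Nicholas cyclisation and sets out from 16. Treatment with Co2(CO)8 in CH2Cl2 at rt should give the hexacarbonyldicobalt complex of 16 F1. BF3·OEt2 in CH2Cl2 at −78 °C then opens the epoxide at C10 to the cobalt-stabilised propargylic cation, which is captured by C5 through the same chair and loses a methyl proton, giving the hexacarbonyldicobalt complex of 17 F2. This cation is configurationally mobile, so C10 is set here by the chair in which the very bulky cluster sits equatorial and the methyl axial, which is the configuration required. Oxidative decomplexation with (NH4)2Ce(NO3)6 in acetone at −30 °C returns to the route at 17.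

Step 8. Facial selectivity may be poor because the Felkin preference of the C7 stereocentre and the 1,3-influence of the β-silyloxy group at C8 oppose each other in this syn-configured aldehyde; deprotonation of the alkyne and enolisation of the aldehyde may also consume reagent. The fallback sets out from 13. The Grignard addition is run without regard to selectivity, and the unwanted C6 epimer of 15 F3 (alone or mixed with 15) is oxidised with Dess–Martin periodinane and NaHCO3 in CH2Cl2 to the enone tert-butyl (3R,4R)-4-[(tert-butyldimethylsilyl)oxy]-4-[(2S,3S)-3-ethynyl-3-methyloxiran-2-yl]-3-(3-methylbut-2-enoyl)butanoate F4. Reagent-controlled reduction with (R)-2-methyl-CBS-oxazaborolidine and BH3·SMe2 in THF at −40 °C (the enantiomer that treats the alkenyl arm as the large group) should deliver the 6R alcohol, returning to the route at 15.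

Step 19. Acylation of the hindered C8 hydroxyl may be slow; under the heating needed, the angelate may isomerise to the tiglate and the neighbouring acetate may migrate from O9 to O8. The fallback builds the Z alkene on the ester and sets out from 27. Esterification with 2-[bis(2,2,2-trifluoroethoxy)phosphoryl]propanoic acid, DCC and DMAP (cat.) in CH2Cl2 at 0 °C should give the 8-O-{2-[bis(2,2,2-trifluoroethoxy)phosphoryl]propanoyl} derivative of 27 F5. A Still–Gennari olefination (KN(SiMe3)2, 18-crown-6, THF, −78 °C, then acetaldehyde) should form the Z trisubstituted enoate, returning to the route at 30.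

**Further compounds**

F1 | step 10 | hexacarbonyldicobalt complex of 16 (Co2(CO)6 bridging the C1–C2 alkyne) | CC(C)=C[C@@H](O[Si](CC)(CC)CC)[C@H](CC(=O)OC(C)(C)C)[C@@H](O[Si](C)(C)C(C)(C)C)[C@@H]1O[C@@]1(C)C23[Co]4(=C=O)(=C=O)(=C=O)[Co]2(=C=O)(=C=O)(=C=O)[CH]34
F2 | step 10 | hexacarbonyldicobalt complex of 17 | CC(=C)[C@@H]1[C@@H](O[Si](CC)(CC)CC)[C@H](CC(=O)OC(C)(C)C)[C@@H](O[Si](C)(C)C(C)(C)C)[C@H](O)[C@@]1(C)C23[Co]4(=C=O)(=C=O)(=C=O)[Co]2(=C=O)(=C=O)(=C=O)[CH]34
F3 | step 8 | C6 epimer of 15, tert-butyl (3S,4R)-4-[(tert-butyldimethylsilyl)oxy]-4-[(2S,3S)-3-ethynyl-3-methyloxiran-2-yl]-3-[(1S)-1-hydroxy-3-methylbut-2-en-1-yl]butanoate | CC(C)=C[C@H](O)[C@H](CC(=O)OC(C)(C)C)[C@@H](O[Si](C)(C)C(C)(C)C)[C@@H]1O[C@@]1(C)C#C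
F4 | step 8 | tert-butyl (3R,4R)-4-[(tert-butyldimethylsilyl)oxy]-4-[(2S,3S)-3-ethynyl-3-methyloxiran-2-yl]-3-(3-methylbut-2-enoyl)butanoate | CC(C)=CC(=O)[C@H](CC(=O)OC(C)(C)C)[C@@H](O[Si](C)(C)C(C)(C)C)[C@@H]1O[C@@]1(C)C#C
F5 | step 19 | 8-O-{2-[bis(2,2,2-trifluoroethoxy)phosphoryl]propanoyl} derivative of 27 (epimers at the phosphonate carbon) | C=C1C(=O)O[C@H]2[C@H]1[C@@H](OC(=O)C(C)P(=O)(OCC(F)(F)F)OCC(F)(F)F)[C@H](OC(C)=O)[C@@](C)(C#C)[C@@H]2C(=C)C
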